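Seconds per round of the enzyme are the unit to think in for this flask.

    starting material + free enzyme ⇌ first complex (K1 = 65 M⁻¹, k1 = 2.4 × 10⁵ M⁻¹ s⁻¹)
    first complex → loaded enzyme + first product (k2 = 76 s⁻¹)
    second substrate + loaded enzyme ⇌ second complex (K3 = 66 M⁻¹, k3 = 6.2 × 10⁵ M⁻¹ s⁻¹)
    second complex → free enzyme + target (k4 = 91 s⁻¹)
    solid second substrate ⇌ second substrate, rate k5*(cs5 - [second substrate]) while solid is left; crystals form when [second substrate] > cs5 (cs5 = 8.3 mM, k5 = 0.0045 s⁻¹)
    2 free enzyme → spent catalyst (k6 = 3000 M⁻¹ s⁻¹)

starting material 0.014 M; solid second substrate 5.00 equiv; free enzyme 0.01 mol%; time 2.5 min

- amount of target at 2.5 min, in percent of the starting material charged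
- concentration of second substrate in solution at 2.5 min, in percent of saturation

- two of one species on the left: rate k times its square, two consumed each time
- solid second substrate is a solid; its amount is given per volume of the solution
- at the start none of the solid second substrate is in solution
- run time (flask): 2.5 min

A round has two halves, and in steady state their times add. The first half, free enzyme to loaded enzyme, lasts the breakdown time of the first complex, stretched by one plus a Michaelis constant over the starting material. That constant is 15.7 mM, so at the charge this half takes 0.0279 s. The second half has the same form, with constant 15.3 mM and second substrate in the denominator.

Setting the halves equal gives 9.93 mM: this is the crossing level, the concentration of second substrate at which both halves take equal time. Solubility, 8.3 mM, is lower than that, so with starting material at its charge the second half is the longer one at every level up to solubility.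

First try: with no enzyme the solution reaches 49.1% of saturation, or 4.07 mM. A round there lasts 0.0802 s, which gives 18.7% target.

But the solution starts empty and the enzyme draws it down. At 2.04 mM, half that level, a round lasts 0.121 s, so the enzyme removes second substrate with a pseudo-first-order constant of 0.00566 s⁻¹, larger than the dissolution coefficient. In this reckoning the level climbs at the sum of the two towards 3.68 mM. I commit to 34.6% of saturation and 10.9% target.

Does falling starting material move the crossing? Yes, to 8.98 mM, which is still higher than solubility.

Does the catalyst die? As a rough figure, give free enzyme the first half's share of the round, 23.1%; that puts its loss time near 37.5 min, longer than the run.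

The forecast gives 9.6% (8.3% to 11%) and 36.5% (33% to 40%), lower than my target and higher than my level, saying that “turnover eats into that”.

The simulation gives 10.5% and 35.3%. At 2.5 min in this flask, loaded enzyme and second complex hold 68.5% of the catalyst, against 29.7% in free enzyme and first complex and 1.75% as spent catalyst. The crossing, 9.93 mM at the charge, stands at 9.01 mM with 89% of the starting material left, and second substrate at 0.00293 M is below it. At that level the second half of a round takes 2.31 times as long as the first.

In the neighbour flask read at 10 min, 44% of the starting material is left, which lowers the crossing to 4.71 mM. Second substrate there, 0.00496 M, is close to it, so the halves should run level. Computed, that flask has 39.5% of its catalyst in free enzyme and first complex, 37.9% in loaded enzyme and second complex, and 22.6% as spent catalyst, with 55.9% target.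

(All constants are invented; no experiment stands behind them.)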